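**Plan**
- Retrosynthesis (drimane numbering: decalin C1–C10, C11 = CH2O on C9): the C11–O aryl ether is cut first (scopoletin); then one C4 methyl is returned to CHO, C1–C2 to an alkene and C3–OH to C3–B(pin).
- Ring A is then a cyclohexene in which carbinol carbon C3 and ring-fusion carbon C10 sit 1,4 across C1=C2, and C4–C5 is a two-carbon unit. Bonds C3–C4 and C5–C10 are cut together (retro-[4+2]) to a C3=C2–C1=C10 boryl diene and a C4=C5 enal joined by C6–C7=C8–C9, the carbons of ring B.
- The open chain is cut at C2–C1 (Heck), C4=C5 (cross-metathesis), C10–CH3 (carboalumination), C9–C11 ([2,3]-Wittig–Still shift) and C6–C7 (allylation).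
- Forward: linear chain assembly, then rings B and A close in one intramolecular Diels–Alder step; C–B oxidation, alkene reduction, CHO-to-CH3 reduction and etherification finish.
- Stereochemistry: the C7 carbinol comes from a Brown allylation and is transferred to C9 (with the Z-C7=C8 alkene) in the sigmatropic shift. C9 then steers the cycloaddition, whose diene/dienophile geometry and endo transition state set C3, C5 and C10.

Key step: step 9

Remark: the target is read as the 9-epi-drimane series, with H-5 trans to the C10 methyl, the CH2OAr group on C9 trans to the C10 methyl, and the axial C3 hydroxyl cis to H-5 (α face when the C10 methyl is β).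

**Route**

Step 1
Reactants: 1 3-(trimethylsilyl)prop-2-ynal; 2 2-(triphenyl-λ5-phosphanylidene)propanal
Product: 3 (2E)-2-methyl-5-(trimethylsilyl)pent-2-en-4-ynal
Conditions: CH2Cl2, 0 °C to rt
Reagents that add atoms: none
Why: Wittig olefination with a formyl-stabilised ylide is E-selective (formyl trans to the alkynyl group), and the α-branched enal formed should react with the ylide far more slowly than the ynal.

Step 2
Reactants: 3 (2E)-2-methyl-5-(trimethylsilyl)pent-2-en-4-ynal
Product: 5 (4S,5E)-5-methyl-8-(trimethylsilyl)octa-1,5-dien-7-yn-4-ol, via borinate ester 4 (not isolated)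
Conditions: (−)-Ipc2B(allyl), Et2O, −78 °C; then NaBO3·4H2O, THF/H2O, rt
Reagents that add atoms: (−)-B-allyldiisopinocampheylborane, C=CCB([C@@H]1C[C@@H]2C[C@H]([C@H]1C)C2(C)C)[C@@H]1C[C@@H]2C[C@H]([C@H]1C)C2(C)C
Why: Brown allylation through a chair Zimmerman–Traxler transition state; the reagent derived from (+)-α-pinene should add to the Si face of the enal and set the (S)-carbinol at C7.

Step 3
Reactants: 5 (4S,5E)-5-methyl-8-(trimethylsilyl)octa-1,5-dien-7-yn-4-ol
Product: 6 tributyl({[(4S,5E)-5-methyl-8-(trimethylsilyl)octa-1,5-dien-7-yn-4-yl]oxy}methyl)stannane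
Conditions: KH, THF, 0 °C; then Bu3SnCH2I, 18-crown-6 (cat.), 0 °C to rt
Reagents that add atoms: tributyl(iodomethyl)stannane, CCCC[Sn](CI)(CCCC)CCCC
Why: Williamson etherification of the potassium alkoxide with the reactive α-stannyl iodide (Still protocol) does not touch the carbinol stereocentre.

Step 4
Reactants: 6 tributyl({[(4S,5E)-5-methyl-8-(trimethylsilyl)octa-1,5-dien-7-yn-4-yl]oxy}methyl)stannane
Product: 9 tert-butyldimethyl({(2R,3Z)-3-methyl-2-[(trimethylsilyl)ethynyl]hepta-3,6-dien-1-yl}oxy)silane, via lithiomethyl ether 7 (not isolated), via lithium alkoxide 8 (not isolated)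
Conditions: n-BuLi, THF, −78 °C; then TBSOTf, −78 to 0 °C
Reagents that add atoms: tert-butyldimethylsilyl trifluoromethanesulfonate, CC(C)(C)[Si](C)(C)OS(=O)(=O)C(F)(F)F
Why: Tin–lithium exchange triggers the [2,3]-Wittig–Still rearrangement through a five-membered envelope in which the allyl group on C7 sits pseudoaxial to avoid A(1,2) strain with the C8 methyl, which should give the Z-C7=C8 alkene and transfer chirality suprafacially from C7–O to the new C9–C11 bond, and the lithium alkoxide is silylated in the same flask.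

Step 5
Reactants: 9 tert-butyldimethyl({(2R,3Z)-3-methyl-2-[(trimethylsilyl)ethynyl]hepta-3,6-dien-1-yl}oxy)silane
Product: 10 tert-butyl{[(2S,3Z)-2-ethynyl-3-methylhepta-3,6-dien-1-yl]oxy}dimethylsilane
Conditions: K2CO3, MeOH, rt
Reagents that add atoms: none
Why: Methanolysis cleaves only the alkynyl C–Si bond; the silyl ether and the C9 stereocentre (descriptor changes by priority only) are unaffected.

Step 6
Reactants: 10 tert-butyl{[(2S,3Z)-2-ethynyl-3-methylhepta-3,6-dien-1-yl]oxy}dimethylsilane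
Product: 12 tert-butyl{[(2R,3Z)-2-[(1E)-1-iodoprop-1-en-2-yl]-3-methylhepta-3,6-dien-1-yl]oxy}dimethylsilane, via alkenylalane 11 (not isolated)
Conditions: Me3Al (3 equiv), Cp2ZrCl2 (0.3 equiv), H2O (1 equiv), CH2Cl2, −30 to 0 °C; then I2, THF, −30 to 0 °C
Reagents that add atoms: trimethylaluminium, C[Al](C)C; iodine, II
Why: Negishi zirconium-catalysed syn-carboalumination places CH3 on C10 and aluminium on C1, and iodinolysis with retention should give the E-iodide with C9 trans to iodine; the alkenes are inert under these conditions.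

Step 7
Reactants: 12 tert-butyl{[(2R,3Z)-2-[(1E)-1-iodoprop-1-en-2-yl]-3-methylhepta-3,6-dien-1-yl]oxy}dimethylsilane
Product: 13 (2E,5Z,7R,8E)-7-{[(tert-butyldimethylsilyl)oxy]methyl}-9-iodo-2,6,8-trimethylnona-2,5,8-trienal
Conditions: methacrolein (10 equiv), second-generation Hoveyda–Grubbs catalyst (H2IMes)Cl2Ru=CH(2-iPrO-C6H4) (5 mol %), CH2Cl2, 40 °C
Reagents that add atoms: methacrolein, C=C(C)C=O
Why: Cross-metathesis of the only monosubstituted alkene with methacrolein should give the E-2-methyl-2-enal, while the trisubstituted alkene and the iodoalkene do not engage the ruthenium carbene.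

Step 8
Reactants: 13 (2E,5Z,7R,8E)-7-{[(tert-butyldimethylsilyl)oxy]methyl}-9-iodo-2,6,8-trimethylnona-2,5,8-trienal
Product: 14 (2E,5Z,7R,8E,10E)-7-{[(tert-butyldimethylsilyl)oxy]methyl}-2,6,8-trimethyl-11-(4,4,5,5-tetramethyl-1,3,2-dioxaborolan-2-yl)undeca-2,5,8,10-tetraenal
Conditions: vinyl-B(pin) (2 equiv), Pd(OAc)2 (5 mol %), P(o-tol)3 (10 mol %), AgOAc (1.2 equiv), MeCN, 50 °C
Reagents that add atoms: 4,4,5,5-tetramethyl-2-vinyl-1,3,2-dioxaborolane, C=CB1OC(C)(C)C(C)(C)O1
Why: Heck–Mizoroki coupling of the alkenyl iodide with the vinylboronate (AgOAc suppresses Suzuki transfer) retains the C10=C1 geometry and should give the E-C2=C3 alkenylboronate after syn β-hydride elimination.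

Step 9
Reactants: 14 (2E,5Z,7R,8E,10E)-7-{[(tert-butyldimethylsilyl)oxy]methyl}-2,6,8-trimethyl-11-(4,4,5,5-tetramethyl-1,3,2-dioxaborolan-2-yl)undeca-2,5,8,10-tetraenal
Product: 16 (1S,2R,4aS,5R,8aR)-5-{[(tert-butyldimethylsilyl)oxy]methyl}-2-hydroxy-1,4a,6-trimethyl-1,2,4a,5,8,8a-hexahydronaphthalene-1-carbaldehyde (drimane numbering: 3α-OH, 4α-CHO, 5α-H, 9α-CH2OTBS, 10β-CH3, C1=C2, C7=C8), via allylboronate 15 (not isolated)
Conditions: Me2AlCl (1.3 equiv), CH2Cl2 (0.005 M), −78 to −30 °C; then aq NaHCO3, 30% H2O2, THF, 0 °C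
Reagents that add atoms: hydrogen peroxide, OO
Why: Coordination of Me2AlCl to the formyl oxygen lowers the enal LUMO and the C3=C2–C1=C10 boryl diene adds across C4=C5 in a concerted, asynchronous [4+2] cycloaddition in which the C5–C10 bond leads, after which buffered peroxide converts the allylic C3–B bond into C3–OH by 1,2-migration with retention. The closest known reactions are the Lewis-acid-promoted type 1 intramolecular Diels–Alder reaction of 2-methyl-2,7,9-trienals and the Diels–Alder/oxidation sequence of 1-(pinacolboryl)-1,3-dienes. Ring A (C1–C5, C10) is closed by the cycloaddition itself through both new bonds, and ring B (C5–C10) is closed at the same moment by the C5–C10 bond as the fused ring of the four-atom C6–C7=C8–C9 tether, whose Z-alkene holds the two ends together. The trans ring fusion (H-5 trans to the C10 methyl) should follow from the transition state with the tether exo and the aluminium-bound formyl group endo, which the E-enal makes one and the same arrangement; C3 follows from the E-boryl terminus, which places boron and then oxygen cis to C9 and trans to the C10 methyl; C4 carries the formyl group on the α face and loses its stereogenicity later. Absolute control comes from C9, whose CH2OTBS group should take the pseudoaxial position in the forming ring B to escape A(1,2) strain with the methyl groups on C8 and C10, so that the dienophile adds to the diene face that leaves C11 trans to the C10 methyl. The step needs endo over exo selectivity (Lewis acid, and the inside methyl on C10 that disfavours the tether-endo mode), π-facial selectivity (C9) and chemoselectivity against intermolecular allylboration of the aldehyde by 15 (low temperature, high dilution, immediate oxidation).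

Step 10
Reactants: 16 (1S,2R,4aS,5R,8aR)-5-{[(tert-butyldimethylsilyl)oxy]methyl}-2-hydroxy-1,4a,6-trimethyl-1,2,4a,5,8,8a-hexahydronaphthalene-1-carbaldehyde
Product: 17 (1S,2R,4aS,5R,8aR)-5-{[(tert-butyldimethylsilyl)oxy]methyl}-2-hydroxy-1,4a,6-trimethyl-1,2,3,4,4a,5,8,8a-octahydronaphthalene-1-carbaldehyde
Conditions: KO2CN=NCO2K (excess, portionwise), AcOH, MeOH/CH2Cl2, 0 °C to rt
Reagents that add atoms: none
Why: Diimide generated in the flask transfers H2 in a concerted syn fashion to the cis-disubstituted C1=C2 alkene much faster than to the trisubstituted C7=C8 alkene and does not reduce the aldehyde.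

Step 11
Reactants: 17 (1S,2R,4aS,5R,8aR)-5-{[(tert-butyldimethylsilyl)oxy]methyl}-2-hydroxy-1,4a,6-trimethyl-1,2,3,4,4a,5,8,8a-octahydronaphthalene-1-carbaldehyde
Product: 19 (2R,4aS,5R,8aR)-5-{[(tert-butyldimethylsilyl)oxy]methyl}-1,1,4a,6-tetramethyl-1,2,3,4,4a,5,8,8a-octahydronaphthalen-2-ol, via tosylhydrazone 18 (not isolated)
Conditions: TsNHNH2, THF, 50 °C; then catecholborane, CHCl3, 0 °C; then NaOAc·3H2O, 60 °C
Reagents that add atoms: none
Why: Caglioti–Kabalka deoxygenation, in which hydride adds to the C=N bond of the tosylhydrazone and loss of sulfinate and N2 leaves the second C4 methyl, under conditions mild enough to avoid retro-aldol cleavage of the β-hydroxy aldehyde.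

Step 12
Reactants: 19 (2R,4aS,5R,8aR)-5-{[(tert-butyldimethylsilyl)oxy]methyl}-1,1,4a,6-tetramethyl-1,2,3,4,4a,5,8,8a-octahydronaphthalen-2-ol
Product: 20 (2R,4aS,5R,8aR)-5-(hydroxymethyl)-1,1,4a,6-tetramethyl-1,2,3,4,4a,5,8,8a-octahydronaphthalen-2-ol
Conditions: TBAF, THF, rt
Reagents that add atoms: none
Why: Fluoride cleaves the primary silyl ether through the strong Si–F bond without affecting the alkene or any stereocentre.

Step 13
Reactants: 20 (2R,4aS,5R,8aR)-5-(hydroxymethyl)-1,1,4a,6-tetramethyl-1,2,3,4,4a,5,8,8a-octahydronaphthalen-2-ol; 21 scopoletin (7-hydroxy-6-methoxy-2H-chromen-2-one)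
Product: 22 7-{[(1R,4aR,6R,8aS)-6-hydroxy-2,5,5,8a-tetramethyl-1,4,4a,5,6,7,8,8a-octahydronaphthalen-1-yl]methoxy}-6-methoxy-2H-chromen-2-one
Conditions: PPh3, DIAD, THF, 0 to 40 °C
Reagents that add atoms: none
Why: Mitsunobu etherification, in which the acidic 7-OH of scopoletin displaces the oxyphosphonium of the primary C11 alcohol while the axial, neopentyl-type secondary C3-OH is too hindered to be activated, so no stereocentre is touched.

**Compound list**

1 | 3-(trimethylsilyl)prop-2-ynal | C[Si](C)(C)C#CC=O | starting material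
2 | 2-(triphenyl-λ5-phosphanylidene)propanal | CC(C=O)=P(c1ccccc1)(c1ccccc1)c1ccccc1 | starting material
3 | (2E)-2-methyl-5-(trimethylsilyl)pent-2-en-4-ynal | C[Si](C)(C)C#C/C=C(\C)C=O | intermediate
4 | (4S,5E)-5-methyl-8-(trimethylsilyl)octa-1,5-dien-7-yn-4-yl diisopinocampheylborinate (Ipc groups from (+)-α-pinene) | C=CC[C@H](OB([C@@H]1C[C@@H]2C[C@H]([C@H]1C)C2(C)C)[C@@H]1C[C@@H]2C[C@H]([C@H]1C)C2(C)C)/C(C)=C/C#C[Si](C)(C)C | intermediate
5 | (4S,5E)-5-methyl-8-(trimethylsilyl)octa-1,5-dien-7-yn-4-ol | C=CC[C@H](O)/C(C)=C/C#C[Si](C)(C)C | intermediate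
6 | tributyl({[(4S,5E)-5-methyl-8-(trimethylsilyl)octa-1,5-dien-7-yn-4-yl]oxy}methyl)stannane | C=CC[C@H](OC[Sn](CCCC)(CCCC)CCCC)/C(C)=C/C#C[Si](C)(C)C | intermediate
7 | ({[(4S,5E)-5-methyl-8-(trimethylsilyl)octa-1,5-dien-7-yn-4-yl]oxy}methyl)lithium | C=CC[C@H](OC[Li])/C(C)=C/C#C[Si](C)(C)C | intermediate
8 | lithium (2R,3Z)-3-methyl-2-[(trimethylsilyl)ethynyl]hepta-3,6-dien-1-olate | [Li+].[O-]C[C@@H](C#C[Si](C)(C)C)/C(C)=C\CC=C | intermediate
9 | tert-butyldimethyl({(2R,3Z)-3-methyl-2-[(trimethylsilyl)ethynyl]hepta-3,6-dien-1-yl}oxy)silane | CC(C)(C)[Si](C)(C)OC[C@@H](C#C[Si](C)(C)C)/C(C)=C\CC=C | intermediate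
10 | tert-butyl{[(2S,3Z)-2-ethynyl-3-methylhepta-3,6-dien-1-yl]oxy}dimethylsilane | CC(C)(C)[Si](C)(C)OC[C@@H](C#C)/C(C)=C\CC=C | intermediate
11 | [(1E,3R,4Z)-3-{[(tert-butyldimethylsilyl)oxy]methyl}-2,4-dimethylocta-1,4,7-trien-1-yl]dimethylalumane | CC(C)(C)[Si](C)(C)OC[C@@H](/C(C)=C/[Al](C)C)/C(C)=C\CC=C | intermediate
12 | tert-butyl{[(2R,3Z)-2-[(1E)-1-iodoprop-1-en-2-yl]-3-methylhepta-3,6-dien-1-yl]oxy}dimethylsilane | CC(C)(C)[Si](C)(C)OC[C@@H](/C(C)=C/I)/C(C)=C\CC=C | intermediate
13 | (2E,5Z,7R,8E)-7-{[(tert-butyldimethylsilyl)oxy]methyl}-9-iodo-2,6,8-trimethylnona-2,5,8-trienal | CC(C)(C)[Si](C)(C)OC[C@@H](/C(C)=C/I)/C(C)=C\C/C=C(\C)C=O | intermediate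
14 | (2E,5Z,7R,8E,10E)-7-{[(tert-butyldimethylsilyl)oxy]methyl}-2,6,8-trimethyl-11-(4,4,5,5-tetramethyl-1,3,2-dioxaborolan-2-yl)undeca-2,5,8,10-tetraenal | CC(C)(C)[Si](C)(C)OC[C@@H](/C(C)=C/C=C/B1OC(C)(C)C(C)(C)O1)/C(C)=C\C/C=C(\C)C=O | intermediate
15 | (1R,2R,4aS,5R,8aR)-5-{[(tert-butyldimethylsilyl)oxy]methyl}-1,4a,6-trimethyl-2-(4,4,5,5-tetramethyl-1,3,2-dioxaborolan-2-yl)-1,2,4a,5,8,8a-hexahydronaphthalene-1-carbaldehyde (drimane numbering: 3α-B(pin), 4α-CHO) | CC(C)(C)[Si](C)(C)OC[C@@H]1C(C)=CC[C@H]2[C@](C)(C=O)[C@H](B3OC(C)(C)C(C)(C)O3)C=C[C@]12C | intermediate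
16 | (1S,2R,4aS,5R,8aR)-5-{[(tert-butyldimethylsilyl)oxy]methyl}-2-hydroxy-1,4a,6-trimethyl-1,2,4a,5,8,8a-hexahydronaphthalene-1-carbaldehyde | CC(C)(C)[Si](C)(C)OC[C@@H]1C(C)=CC[C@H]2[C@](C)(C=O)[C@H](O)C=C[C@]12C | intermediate
17 | (1S,2R,4aS,5R,8aR)-5-{[(tert-butyldimethylsilyl)oxy]methyl}-2-hydroxy-1,4a,6-trimethyl-1,2,3,4,4a,5,8,8a-octahydronaphthalene-1-carbaldehyde | CC(C)(C)[Si](C)(C)OC[C@@H]1C(C)=CC[C@H]2[C@](C)(C=O)[C@H](O)CC[C@]12C | intermediate
18 | (E)-N'-tosylhydrazone of 17 | CC(C)(C)[Si](C)(C)OC[C@@H]1C(C)=CC[C@H]2[C@](C)(/C=N/NS(=O)(=O)c3ccc(C)cc3)[C@H](O)CC[C@]12C | intermediate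
19 | (2R,4aS,5R,8aR)-5-{[(tert-butyldimethylsilyl)oxy]methyl}-1,1,4a,6-tetramethyl-1,2,3,4,4a,5,8,8a-octahydronaphthalen-2-ol | CC(C)(C)[Si](C)(C)OC[C@@H]1C(C)=CC[C@H]2C(C)(C)[C@H](O)CC[C@]12C | intermediate
20 | (2R,4aS,5R,8aR)-5-(hydroxymethyl)-1,1,4a,6-tetramethyl-1,2,3,4,4a,5,8,8a-octahydronaphthalen-2-ol | OC[C@@H]1C(C)=CC[C@H]2C(C)(C)[C@H](O)CC[C@]12C | intermediate
21 | scopoletin (7-hydroxy-6-methoxy-2H-chromen-2-one) | COc1cc2ccc(=O)oc2cc1O | starting material
22 | 7-{[(1R,4aR,6R,8aS)-6-hydroxy-2,5,5,8a-tetramethyl-1,4,4a,5,6,7,8,8a-octahydronaphthalen-1-yl]methoxy}-6-methoxy-2H-chromen-2-one | COc1cc2ccc(=O)oc2cc1OC[C@@H]1C(C)=CC[C@H]2C(C)(C)[C@H](O)CC[C@]12C | target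

**Totals and risks**

Total step count: 13. Longest linear sequence: 13 steps (from 1 to 22).

Steps most likely to fail:

1. Step 9. The cycloaddition at the fully substituted C10 terminus of the weakly activated boryl diene may be slow, which would let Lewis-acid-promoted intermolecular allylboration of the formyl group by 15 compete, and endo or π-facial selectivity may erode. The fallback sets out from 14 and comes back at 16. The boron is exchanged for oxygen before the cycloaddition: Cu(OAc)2/Et3N-promoted, stereoretentive coupling of 14 with 4-methoxybenzyl alcohol should give the (E)-dienyl 4-methoxybenzyl ether F1. This donor diene is polarity-matched with the enal (C10 nucleophilic, C3 oxocarbenium-stabilised) and should undergo the same type 1 intramolecular Diels–Alder reaction with Me2AlCl at −78 °C, or in toluene at 80 °C, to give the C3 4-methoxybenzyl ether cycloadduct F2 with no allylmetal present. DDQ in CH2Cl2/pH 7 buffer then frees the allylic alcohol 16.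

2. Step 4. A [1,2]-shift or addition of the α-alkoxy carbanion (or of n-BuLi) to the conjugated enyne may compete, and Z selectivity or chirality transfer may erode.

3. Step 13. Displacement of the oxyphosphonium at the β-branched, axial C11 next to quaternary C10 may be slow, so that the azodicarboxylate-derived hydrazide is alkylated instead or the alcohol is recovered. The fallback sets out from 20 and comes back at 22. Selective sulfonylation of the primary hydroxyl (Tf2O, 2,6-lutidine, CH2Cl2, −78 °C) gives the primary triflate F3, which is displaced at 0 °C to rt by the caesium salt of 21 (Cs2CO3, MeCN), a free phenoxide acting on a discrete and far more reactive electrophile, to give 22.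

Further compounds
F1 | step 9 | (2E,5Z,7R,8E,10E)-7-{[(tert-butyldimethylsilyl)oxy]methyl}-11-[(4-methoxybenzyl)oxy]-2,6,8-trimethylundeca-2,5,8,10-tetraenal | CC(C)(C)[Si](C)(C)OC[C@@H](/C(C)=C/C=C/OCc1ccc(OC)cc1)/C(C)=C\C/C=C(\C)C=O
F2 | step 9 | (1S,2R,4aS,5R,8aR)-5-{[(tert-butyldimethylsilyl)oxy]methyl}-2-[(4-methoxybenzyl)oxy]-1,4a,6-trimethyl-1,2,4a,5,8,8a-hexahydronaphthalene-1-carbaldehyde | CC(C)(C)[Si](C)(C)OC[C@@H]1C(C)=CC[C@H]2[C@](C)(C=O)[C@H](OCc3ccc(OC)cc3)C=C[C@]12C
F3 | step 13 | [(1R,4aR,6R,8aS)-6-hydroxy-2,5,5,8a-tetramethyl-1,4,4a,5,6,7,8,8a-octahydronaphthalen-1-yl]methyl trifluoromethanesulfonate | O=S(=O)(OC[C@@H]1C(C)=CC[C@H]2C(C)(C)[C@H](O)CC[C@]12C)C(F)(F)F
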